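Everything rests on cutting the piperidine ring away from C8 of the chromone A ring: C2' derives from the aldehyde carbon of 2,4,6-trimethoxybenzaldehyde, an arene whose two ortho oxygens are still equivalent, so the heterocycle can be installed before the pyranone ring tells them apart. In one flask the key step adds 4-chlorobutylmagnesium bromide to an (S)-N-tert-butanesulfinyl aldimine, which forms C2'–C3' and sets C2' as R, and base then joins N1' to C6' with loss of chloride, completing the piperidine ring. Its precursor is the E-sulfinimine of that aldehyde, free of phenols. N-Methylation, acetylation with ortho-demethylation, Claisen condensation, cyclodehydration and ether cleavage then build the flavone.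

Key step: step 3

Remarks on the chemistry:
- Primed locants (N1', C2'–C6') denote the piperidine, unprimed locants the chromone.
- Methyl ethers are kept on the precursor because they survive the organometallic step, leave no ortho or para phenol next to C2' until the pyranone is closed, and permit the regioselective Lewis-acid demethylation of step 5.
- In step 5 the cleaved O-methyl group is assumed to leave as methyl acetate.

Step 1
Reactants: 1 2,4,6-trimethoxybenzaldehyde; 2 (S)-2-methylpropane-2-sulfinamide
Product: 3 (S,E)-2-methyl-N-(2,4,6-trimethoxybenzylidene)propane-2-sulfinamide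
Conditions: Ti(OEt)4 (2 equiv), THF, 60 °C; brine work-up
Reagents that add atoms: none
Why: Titanium(IV) ethoxide-mediated condensation of tert-butanesulfinamide with an aldehyde (sulfinimine formation) should give the E-aldimine alone even from this hindered, electron-rich aldehyde, because the titanium reagent serves as Lewis acid and as water scavenger, and the sulfur stereocentre is carried over unchanged.

Step 2
Reactants: 4 1-bromo-4-chlorobutane
Product: 5 4-chlorobutylmagnesium bromide
Conditions: Mg turnings, I2 (cat.), Et2O, 20–35 °C; titrate, use the same day
Reagents that add atoms: magnesium, [Mg]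
Why: Grignard formation by insertion of magnesium should take place only at the C–Br bond, since the primary C–Cl bond inserts far more slowly in ether at this temperature and the reagent cannot readily close a four-membered ring on its own chloride.

Step 3
Reactants: 3 (S,E)-2-methyl-N-(2,4,6-trimethoxybenzylidene)propane-2-sulfinamide; 5 4-chlorobutylmagnesium bromide
Product: 7 (R)-1-[(S)-tert-butylsulfinyl]-2-(2,4,6-trimethoxyphenyl)piperidine, via open-chain chloropentyl sulfinamide 6 (not isolated)
Conditions: 5 (1.5–2 equiv, Et2O), toluene, −78 → −20 °C; then LiHMDS (THF), −20 °C → rt; H2O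
Reagents that add atoms: none
Why: Coordination of the sulfinyl oxygen to magnesium should organise a six-membered chair transition state (tert-butyl equatorial, aryl equatorial) in which the 4-chlorobutyl group passes from magnesium to the Re face of the (S_S)-E-aldimine carbon and forms C2'–C3'; the closest known reaction type is the 1,2-addition of Grignard reagents to N-tert-butanesulfinyl aldimines, here joined in one flask to the known base-induced cyclisation of ω-chloroalkyl sulfinamides. LiHMDS then turns the magnesium sulfinamide into a more nucleophilic lithium amide, whose nitrogen displaces chloride at C6' in a 6-exo-tet SN2 closure that forms N1'–C6' and the piperidine ring. The one new stereocentre, C2', is controlled by the sulfur stereocentre of the auxiliary and should be R, since the aryl group outranks the new chain. The step needs imine facial selectivity, secured by the exclusive E geometry of the aldimine, by the two identical ortho substituents (either arene rotamer presents the same environment) and by toluene as a non-coordinating medium that leaves the sulfinyl oxygen as the best ligand for magnesium. It also needs the reagent to attack C=N and not its own primary C–Cl bond, which the low temperature secures, and N- rather than O-alkylation in the closure, which the six-membered ring size favours.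

Step 4
Reactants: 7 (R)-1-[(S)-tert-butylsulfinyl]-2-(2,4,6-trimethoxyphenyl)piperidine
Product: 9 (2R)-1-methyl-2-(2,4,6-trimethoxyphenyl)piperidine, via secondary amine 8 (not isolated)
Conditions: HCl (4 M in dioxane), MeOH, 0 °C, 30 min; evaporate; then Et3N, 37% aq. CH2O, NaBH(OAc)3, DCE, rt; aq. NaHCO3
Reagents that add atoms: formaldehyde, C=O
Why: Acidolysis of the N–S bond (standard sulfinamide cleavage) followed by Borch-type reductive amination with formaldehyde should exchange the auxiliary for N-methyl without touching C2', because no bond to C2' is made or broken, the only iminium ion formed is the exocyclic N=CH2, and the acid stage is short and cold so that the trioxygenated benzylic C–N bond does not ionise.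

Step 5
Reactants: 9 (2R)-1-methyl-2-(2,4,6-trimethoxyphenyl)piperidine
Product: 10 1-{2-hydroxy-4,6-dimethoxy-3-[(2R)-1-methylpiperidin-2-yl]phenyl}ethan-1-one
Conditions: Ac2O (3 equiv), BF3·OEt2 (5 equiv), CH2Cl2, 0 °C → rt; aq. Na2CO3
Reagents that add atoms: acetic anhydride, CC(=O)OC(C)=O
Why: Friedel–Crafts acetylation of the very electron-rich arene at its only kind of free position (C3 and C5 of the aryl ring are equivalent), followed in the same flask by BF3-chelate-assisted cleavage of a methyl ether ortho to the new ketone, should give the 2-hydroxyacetophenone, and the ether lost should be the one flanked by acetyl and piperidinyl, which is twisted out of conjugation and is the most basic and most strained of the three; C2' is not involved.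

Step 6
Reactants: 10 1-{2-hydroxy-4,6-dimethoxy-3-[(2R)-1-methylpiperidin-2-yl]phenyl}ethan-1-one; 11 methyl benzoate
Product: 13 5,7-dimethoxy-8-[(2R)-1-methylpiperidin-2-yl]-2-phenyl-4H-chromen-4-one, via hydroxyaryl 1,3-diketone 12 (not isolated)
Conditions: NaH (4 equiv), DMF, 0 °C → rt; AcOH quench, evaporate; then conc. HCl, AcOH, rt → 50 °C; aq. NaHCO3
Reagents that add atoms: none
Why: Crossed Claisen condensation of the phenoxide–enolate dianion with the non-enolisable ester gives the same o-hydroxyaryl 1,3-diketone that a Baker–Venkataraman rearrangement would give, and acid-catalysed cyclodehydration (attack of the phenol on the enolised benzoyl carbonyl, then loss of water) should close the γ-pyrone so that the phenol oxygen next to the piperidinyl carbon becomes O1 and the piperidine sits at C8.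

Step 7
Reactants: 13 5,7-dimethoxy-8-[(2R)-1-methylpiperidin-2-yl]-2-phenyl-4H-chromen-4-one
Product: 14 5,7-dihydroxy-8-[(2R)-1-methylpiperidin-2-yl]-2-phenyl-4H-chromen-4-one
Conditions: BBr3 (6 equiv), CH2Cl2, −78 °C → rt; H2O, then aq. NaHCO3 to pH 7–8
Reagents that add atoms: none
Why: Lewis-acid cleavage of aryl methyl ethers with BBr3 should free both phenols, the 5-ether first through chelation to the C4 carbonyl and the 7-ether on warming, and working at or below room temperature is meant to avoid acid-promoted ionisation at C2' and Wessely–Moser-type isomerisation of the pyranone.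

Compound list
1 | 2,4,6-trimethoxybenzaldehyde | COc1cc(OC)c(C=O)c(OC)c1 | starting material
2 | (S)-2-methylpropane-2-sulfinamide [(S)-tert-butanesulfinamide] | CC(C)(C)[S@](=O)N | starting material
3 | (S,E)-2-methyl-N-(2,4,6-trimethoxybenzylidene)propane-2-sulfinamide | CC(C)(C)[S@](=O)/N=C/c1c(OC)cc(OC)cc1OC | intermediate
4 | 1-bromo-4-chlorobutane | ClCCCCBr | starting material
5 | 4-chlorobutylmagnesium bromide | ClCCCC[Mg]Br | intermediate
6 | (S)-N-[(1R)-5-chloro-1-(2,4,6-trimethoxyphenyl)pentyl]-2-methylpropane-2-sulfinamide (present in the flask as its N-metal salt) | CC(C)(C)[S@](=O)N[C@H](CCCCCl)c1c(OC)cc(OC)cc1OC | intermediate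
7 | (R)-1-[(S)-tert-butylsulfinyl]-2-(2,4,6-trimethoxyphenyl)piperidine | CC(C)(C)[S@](=O)N1CCCC[C@@H]1c1c(OC)cc(OC)cc1OC | intermediate
8 | (2R)-2-(2,4,6-trimethoxyphenyl)piperidine (present in the flask as its hydrochloride) | N1CCCC[C@@H]1c1c(OC)cc(OC)cc1OC | intermediate
9 | (2R)-1-methyl-2-(2,4,6-trimethoxyphenyl)piperidine | CN1CCCC[C@@H]1c1c(OC)cc(OC)cc1OC | intermediate
10 | 1-{2-hydroxy-4,6-dimethoxy-3-[(2R)-1-methylpiperidin-2-yl]phenyl}ethan-1-one | CN1CCCC[C@@H]1c1c(O)c(C(C)=O)c(OC)cc1OC | intermediate
11 | methyl benzoate | COC(=O)c1ccccc1 | starting material
12 | 1-{2-hydroxy-4,6-dimethoxy-3-[(2R)-1-methylpiperidin-2-yl]phenyl}-3-phenylpropane-1,3-dione | CN1CCCC[C@@H]1c1c(O)c(C(=O)CC(=O)c2ccccc2)c(OC)cc1OC | intermediate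
13 | 5,7-dimethoxy-8-[(2R)-1-methylpiperidin-2-yl]-2-phenyl-4H-chromen-4-one | CN1CCCC[C@@H]1c1c(OC)cc(OC)c2c(=O)cc(-c3ccccc3)oc12 | intermediate
14 | 5,7-dihydroxy-8-[(2R)-1-methylpiperidin-2-yl]-2-phenyl-4H-chromen-4-one | CN1CCCC[C@@H]1c1c(O)cc(O)c2c(=O)cc(-c3ccccc3)oc12 | target

Total step count: 7. Longest linear sequence: 6 steps (1 → 3 → 7 → 9 → 10 → 13 → 14); step 2 is the side branch that supplies the Grignard reagent.

Steps most likely to fail

1. Step 3 (key step). Three processes may spoil it:
- slow addition to an imine carbon that is hindered and electron-rich between two ortho methoxy groups;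
- erosion or reversal of facial selectivity if an ortho methoxy oxygen competes with the sulfinyl oxygen for magnesium;
- incomplete N-alkylative closure, or attack of surplus Grignard reagent at sulfur during the warm-up.

Fallback (sets out from 3, returns at 7): the ring is built by allylation and metathesis instead of alkylative closure. Indium-mediated Barbier allylation of 3 (allyl bromide, In, THF, 60 °C), a closed-transition-state addition of wide scope, should give (S)-2-methyl-N-[(1R)-1-(2,4,6-trimethoxyphenyl)but-3-en-1-yl]propane-2-sulfinamide F1; its diastereomers, should both form, can be separated at this open-chain stage. N-Allylation (LiHMDS, allyl bromide, DMF, 0 °C → rt) should then give (S)-N-allyl-2-methyl-N-[(1R)-1-(2,4,6-trimethoxyphenyl)but-3-en-1-yl]propane-2-sulfinamide F2. Ring-closing metathesis (second-generation Grubbs catalyst, CH2Cl2, 40 °C) should give (2R)-1-[(S)-tert-butylsulfinyl]-2-(2,4,6-trimethoxyphenyl)-1,2,3,6-tetrahydropyridine F3. Saturation of the ring alkene with diimide (TsNHNH2, NaOAc, THF/H2O, 70 °C) returns to 7.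

2. Step 5. Three processes may spoil it:
- cleavage of the other ortho ether, which would send the material into the 6-substituted flavone series;
- Lewis-acid-promoted ionisation of the C2'–N bond or retro-Mannich loss of the piperidine from the trioxygenated ring, with loss of enantiomeric purity or of the side chain;
- demethylation beyond one ether.

Fallback (sets out from 9, returns at 10): acylation and ether cleavage are separated, and a Lewis acid is used only at low temperature. Bromination of 9 at the free arene position (NBS, TFA 1 equiv to hold the amine as its salt, MeCN, 0 °C) should give (2R)-2-(3-bromo-2,4,6-trimethoxyphenyl)-1-methylpiperidine F4. Bromine–lithium exchange and acylation with N-methoxy-N-methylacetamide (n-BuLi, THF, −78 °C) should give 1-{2,4,6-trimethoxy-3-[(2R)-1-methylpiperidin-2-yl]phenyl}ethan-1-one F5. Chelation-controlled mono-demethylation with BCl3 (CH2Cl2, −78 → 0 °C) should then give 10, and the position of the free phenol can be checked on an isolated ketone before the flavone is built.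

3. Step 7. Three processes may spoil it:
- incomplete cleavage of the non-chelated 7-ether;
- acid-promoted reversible heterolysis of the C2'–N bond once the 7-hydroxyl is free (ortho-quinone-methide-type ionisation), which would erode the configuration;
- Wessely–Moser-type opening and reclosure of the pyranone, which would move the piperidine from C8 to C6.

Fallback (sets out from 13, returns at 14): the two ethers are removed in two stages by different mechanisms. BCl3 (CH2Cl2, −78 → 0 °C) should remove only the 5-O-methyl group through the chelate with the C4 carbonyl and give 5-hydroxy-7-methoxy-8-[(2R)-1-methylpiperidin-2-yl]-2-phenyl-4H-chromen-4-one F6. The 7-ether is then cleaved by SN2 attack of thiolate on the methyl group (NaSEt, DMF, 100 °C; neutralise to pH 7) to give 14; under these basic conditions the amine is no leaving group and the pyranone is not reopened by acid.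

Further compounds
F1 | step 3 | (S)-2-methyl-N-[(1R)-1-(2,4,6-trimethoxyphenyl)but-3-en-1-yl]propane-2-sulfinamide | CC(C)(C)[S@](=O)N[C@H](CC=C)c1c(OC)cc(OC)cc1OC
F2 | step 3 | (S)-N-allyl-2-methyl-N-[(1R)-1-(2,4,6-trimethoxyphenyl)but-3-en-1-yl]propane-2-sulfinamide | CC(C)(C)[S@](=O)N(CC=C)[C@H](CC=C)c1c(OC)cc(OC)cc1OC
F3 | step 3 | (2R)-1-[(S)-tert-butylsulfinyl]-2-(2,4,6-trimethoxyphenyl)-1,2,3,6-tetrahydropyridine | CC(C)(C)[S@](=O)N1CC=CC[C@@H]1c1c(OC)cc(OC)cc1OC
F4 | step 5 | (2R)-2-(3-bromo-2,4,6-trimethoxyphenyl)-1-methylpiperidine | CN1CCCC[C@@H]1c1c(OC)c(Br)c(OC)cc1OC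
F5 | step 5 | 1-{2,4,6-trimethoxy-3-[(2R)-1-methylpiperidin-2-yl]phenyl}ethan-1-one | CN1CCCC[C@@H]1c1c(OC)c(C(C)=O)c(OC)cc1OC
F6 | step 7 | 5-hydroxy-7-methoxy-8-[(2R)-1-methylpiperidin-2-yl]-2-phenyl-4H-chromen-4-one | CN1CCCC[C@@H]1c1c(OC)cc(O)c2c(=O)cc(-c3ccccc3)oc12
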